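**Plan**

- Cuts, in order: the C3–C(=O) bond between the pyridone and the trienoyl chain (arylmagnesium plus trienal, then oxidation); both C–O bonds at C1' and C4' of the cyclohexane ring (peroxide bridge, back to a ring diene and O2); the C5–C1' bond (aryllithium plus 3-ethoxycyclohexenone); the chain at C2=C3 and C6=C7 (olefinations) back to an α-branched aldehyde.
- Forward: pyridine bis-ether → 3-pyridylcyclohexenone → 1-pyridylcyclohexa-1,3-diene → 2,3-dioxabicyclo[2.2.2]octene (the only ring closed in the route) → cis-diol → silyl ethers, C3 iodide, N-oxide. The trienal is built separately and joined last, followed by oxidation and one fluoride deprotection.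
- Enabling feature: the oxygens on C1' and C4' of the cyclohexane ring lie on the same face (1,4-cis), the only arrangement an O–O bridge across C1'/C4' of a cyclohexa-1,3-diene can deliver.
- Stereochemistry: the cis-diol comes from the bridge (relative only). C8 (R) comes from auxiliary-controlled hydroxymethylation of an N-butanoyl oxazolidinone. The three E-alkenes come from stabilized phosphorus reagents.

Key step: step 5

Remark: the cis-1-aryl-cyclohexane-1,4-diol unit has a mirror plane through C1' and C4', so a racemic endoperoxide suffices and C8 is the only centre needing absolute control. Working through the configurations shows that the (R)-configured 4-benzyl-oxazolidinone is the auxiliary that leads to (8R). The heterocycle is numbered N1, C2 (O), C3 (acyl), C4 (O), C5 (cyclohexyl), C6 (H) throughout.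

**Route**

Step 1
Reactants: 1 5-bromo-2,4-dichloropyridine; 2 2-(trimethylsilyl)ethanol
Product: 4 5-bromo-2,4-bis[2-(trimethylsilyl)ethoxy]pyridine, via 5-bromo-2-chloro-4-[2-(trimethylsilyl)ethoxy]pyridine 3 (not isolated)
Conditions: NaH (2.6 equiv), 2 (2.5 equiv), THF/DMF 4:1, 0 °C → rt, then 60 °C
Reagents that add atoms: none
Why: Nucleophilic aromatic substitution, in which the alkoxide should displace the C4 chloride (para to N) at room temperature and the C2 chloride (ortho to N) on warming, while the C5 bromide, not activated by the ring nitrogen, stays in place.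

Step 2
Reactants: 4 5-bromo-2,4-bis[2-(trimethylsilyl)ethoxy]pyridine; 5 3-ethoxycyclohex-2-en-1-one
Product: 8 3-{4,6-bis[2-(trimethylsilyl)ethoxy]pyridin-3-yl}cyclohex-2-en-1-one, via {4,6-bis[2-(trimethylsilyl)ethoxy]pyridin-3-yl}lithium 6 (not isolated), via lithium 1-aryl-3-ethoxycyclohex-2-en-1-olate 7 (not isolated)
Conditions: n-BuLi (1.05 equiv), THF, −78 °C; 5, −78 → 0 °C; then 1 M aq. HCl, 0 °C → rt
Reagents that add atoms: water, O
Why: Bromine–lithium exchange, 1,2-addition to the vinylogous ester and acid-mediated ionization and hydrolysis (Stork–Danheiser transposition) should place the pyridyl group on C3 of a cyclohexenone, which fixes the regiochemistry of the later diene.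

Step 3
Reactants: 8 3-{4,6-bis[2-(trimethylsilyl)ethoxy]pyridin-3-yl}cyclohex-2-en-1-one
Product: 10 5-{4,6-bis[2-(trimethylsilyl)ethoxy]pyridin-3-yl}cyclohexa-1,5-dien-1-yl trifluoromethanesulfonate, via lithium 5-arylcyclohexa-1,5-dien-1-olate 9 (not isolated)
Conditions: LiN(iPr)2 (1.1 equiv), THF, −78 °C; PhNTf2, −78 → 0 °C
Reagents that add atoms: N-phenylbis(trifluoromethanesulfonimide), O=S(=O)(N(c1ccccc1)S(=O)(=O)C(F)(F)F)C(F)(F)F
Why: Kinetic deprotonation of the enone at the α'-methylene gives the cross-conjugated dienolate, and its O-triflation should lock the second double bond on the side away from the aryl-bearing alkene (enol triflate formation).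

Step 4
Reactants: 10 5-{4,6-bis[2-(trimethylsilyl)ethoxy]pyridin-3-yl}cyclohexa-1,5-dien-1-yl trifluoromethanesulfonate
Product: 11 5-(cyclohexa-1,3-dien-1-yl)-2,4-bis[2-(trimethylsilyl)ethoxy]pyridine
Conditions: Pd(OAc)2 (5 mol %), PPh3 (10 mol %), HCO2H (2 equiv), Bu3N (3 equiv), DMF, 60 °C
Reagents that add atoms: none
Why: Palladium-catalysed formate reduction of an alkenyl triflate (oxidative addition to zerovalent palladium, formate-to-hydride exchange with loss of CO2, reductive elimination) should replace OTf by H without moving either double bond, leaving the aryl group on the terminal carbon of the ring diene.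

Step 5
Reactants: 11 5-(cyclohexa-1,3-dien-1-yl)-2,4-bis[2-(trimethylsilyl)ethoxy]pyridine
Product: 12 racemic 1-{4,6-bis[2-(trimethylsilyl)ethoxy]pyridin-3-yl}-2,3-dioxabicyclo[2.2.2]oct-5-ene
Conditions: O2, 5,10,15,20-tetraphenylporphyrin (0.5 mol %), visible light (white LED), CH2Cl2, −20 °C; solution used directly in step 6
Reagents that add atoms: dioxygen (reacting as singlet oxygen), O=O
Why: Energy transfer from the excited porphyrin converts ground-state O2 into singlet oxygen, which adds as a two-atom dienophile in a concerted suprafacial [4+2] cycloaddition across C1' and C4' of the s-cis ring diene. The closest known reaction type is the photooxygenation of cyclohexa-1,3-dienes to 2,3-dioxabicyclo[2.2.2]oct-5-enes, as in the formation of ascaridole from α-terpinene. The six-membered 1,2-dioxine ring closes by this intermolecular cycloaddition, both C–O bonds forming in the same event. The two new stereocentres C1' and C4' are fixed relative to each other by the O–O bridge, which can only span one face of the ring, and no absolute control is needed because the derived diol is achiral. The step needs cycloaddition to win over the ene reaction at the C5' and C6' methylenes and over aromatization: the diene is held cisoid by the ring and made electron-rich by the alkoxypyridyl group at its terminus, the bis-ether pyridine is not itself an acceptor for singlet oxygen, and cold base-free conditions should keep the bridgehead C4'–H from starting a Kornblum–DeLaMare rearrangement.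

Step 6
Reactants: 12 racemic 1-{4,6-bis[2-(trimethylsilyl)ethoxy]pyridin-3-yl}-2,3-dioxabicyclo[2.2.2]oct-5-ene
Product: 14 cis-1-{4,6-bis[2-(trimethylsilyl)ethoxy]pyridin-3-yl}cyclohexane-1,4-diol, via cis-1-arylcyclohex-2-ene-1,4-diol 13 (not isolated)
Conditions: H2 (1 atm), Pd/C (10 wt % Pd), EtOAc, rt
Reagents that add atoms: none
Why: Heterogeneous hydrogenation should cleave the weak O–O bond and then saturate the ring alkene, so both hydroxyls keep the cis relationship fixed in step 5 and no stereocentre is touched.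

Step 7
Reactants: 14 cis-1-{4,6-bis[2-(trimethylsilyl)ethoxy]pyridin-3-yl}cyclohexane-1,4-diol
Product: 15 5-[cis-1,4-bis(triethylsilyloxy)cyclohexyl]-2,4-bis[2-(trimethylsilyl)ethoxy]pyridine
Conditions: Et3SiOTf (3 equiv), 2,6-lutidine (5 equiv), CH2Cl2, −78 → 0 °C
Reagents that add atoms: triethylsilyl trifluoromethanesulfonate, CC[Si](CC)(CC)OS(=O)(=O)C(F)(F)F
Why: A silyl triflate with a hindered pyridine base silylates both the secondary and the hindered tertiary hydroxyl, giving fluoride-labile ethers that should survive organometallic reagents, peracid and periodinane.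

Step 8
Reactants: 15 5-[cis-1,4-bis(triethylsilyloxy)cyclohexyl]-2,4-bis[2-(trimethylsilyl)ethoxy]pyridine
Product: 17 5-[cis-1,4-bis(triethylsilyloxy)cyclohexyl]-3-iodo-2,4-bis[2-(trimethylsilyl)ethoxy]pyridine, via 3-lithio derivative of the pyridine 16 (not isolated)
Conditions: n-BuLi (1.3 equiv), THF, −78 → −30 °C; I2, −78 °C
Reagents that add atoms: iodine, II
Why: Directed ortho-metalation, in which C3–H between the two alkoxy groups is the most activated ring proton, so lithiation there and iodine quench should give the 3-iodide.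

Step 9
Reactants: 17 5-[cis-1,4-bis(triethylsilyloxy)cyclohexyl]-3-iodo-2,4-bis[2-(trimethylsilyl)ethoxy]pyridine
Product: 18 5-[cis-1,4-bis(triethylsilyloxy)cyclohexyl]-3-iodo-2,4-bis[2-(trimethylsilyl)ethoxy]pyridine 1-oxide
Conditions: mCPBA (1.5 equiv), CH2Cl2, 0 °C → rt
Reagents that add atoms: 3-chloroperoxybenzoic acid, O=C(OO)c1cccc(Cl)c1
Why: Peracid N-oxidation of the pyridine, made nucleophilic by the 4-alkoxy group, installs the oxygen that becomes the N–OH of the pyridone before any oxidation-sensitive triene is present.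

Step 10
Reactants: 19 (R)-4-benzyl-1,3-oxazolidin-2-one; 20 butanoyl chloride
Product: 22 (4R)-4-benzyl-3-butanoyl-1,3-oxazolidin-2-one, via N-lithio oxazolidinone 21 (not isolated)
Conditions: n-BuLi (1.05 equiv), THF, −78 °C; 20, −78 → 0 °C
Reagents that add atoms: none
Why: N-acylation of the lithiated oxazolidinone with an acid chloride is the standard entry to the imide and leaves the C4 stereocentre untouched.

Step 11
Reactants: 22 (4R)-4-benzyl-3-butanoyl-1,3-oxazolidin-2-one
Product: 24 (4R)-4-benzyl-3-[(2S)-2-(hydroxymethyl)butanoyl]-1,3-oxazolidin-2-one, via chlorotitanium Z-enolate 23 (not isolated)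
Conditions: TiCl4 (1.05 equiv), iPr2NEt (1.1 equiv), CH2Cl2, 0 °C; then 1,3,5-trioxane (1.1 equiv), TiCl4 (1.05 equiv), 0 °C
Reagents that add atoms: 1,3,5-trioxane, C1OCOCO1
Why: Evans-type auxiliary-controlled hydroxymethylation, in which TiCl4-activated formaldehyde attacks the chelated Z-enolate on the face opposite the benzyl group and should set the (2S) centre that becomes C8 (R) of the target.

Step 12
Reactants: 24 (4R)-4-benzyl-3-[(2S)-2-(hydroxymethyl)butanoyl]-1,3-oxazolidin-2-one
Product: 25 (4R)-4-benzyl-3-[(2S)-2-({[tert-butyl(diphenyl)silyl]oxy}methyl)butanoyl]-1,3-oxazolidin-2-one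
Conditions: tBuPh2SiCl (1.1 equiv), imidazole (2 equiv), CH2Cl2, 0 °C → rt
Reagents that add atoms: tert-butyl(chloro)diphenylsilane, CC(C)(C)[Si](Cl)(c1ccccc1)c1ccccc1
Why: Imidazole-mediated silylation of the primary alcohol, with the bulky diphenylsilyl group chosen because it resists the 1,3-oxygen-to-oxygen migration that would racemize the mono-protected diol of step 13.

Step 13
Reactants: 25 (4R)-4-benzyl-3-[(2S)-2-({[tert-butyl(diphenyl)silyl]oxy}methyl)butanoyl]-1,3-oxazolidin-2-one
Product: 26 (2R)-2-({[tert-butyl(diphenyl)silyl]oxy}methyl)butan-1-ol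
Conditions: LiBH4 (1.5 equiv), MeOH (1 equiv), THF, 0 °C
Reagents that add atoms: none
Why: Reductive cleavage of the imide by borohydride releases the primary alcohol and returns the auxiliary without touching the α-centre (the descriptor changes only through the priority switch).

Step 14
Reactants: 26 (2R)-2-({[tert-butyl(diphenyl)silyl]oxy}methyl)butan-1-ol
Product: 27 (2S)-2-({[tert-butyl(diphenyl)silyl]oxy}methyl)butanal
Conditions: Dess–Martin periodinane (1.2 equiv), pyridine, CH2Cl2, 0 °C → rt; used crude at once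
Reagents that add atoms: none
Why: Dess–Martin oxidation under buffered, non-basic conditions should give the α-branched aldehyde without epimerization.

Step 15
Reactants: 27 (2S)-2-({[tert-butyl(diphenyl)silyl]oxy}methyl)butanal; 28 ethyl (E)-4-(diethoxyphosphoryl)but-2-enoate
Product: 29 ethyl (2E,4E,6R)-6-({[tert-butyl(diphenyl)silyl]oxy}methyl)octa-2,4-dienoate
Conditions: 28 (1.2 equiv), LiN(SiMe3)2 (1.15 equiv), THF, −78 °C; then 27, −78 → 0 °C
Reagents that add atoms: none
Why: Horner–Wadsworth–Emmons olefination with the preformed vinylogous phosphonate anion should give the new C4=C5 bond E-selectively, and addition of the aldehyde at low temperature limits its enolization.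

Step 16
Reactants: 29 ethyl (2E,4E,6R)-6-({[tert-butyl(diphenyl)silyl]oxy}methyl)octa-2,4-dienoate
Product: 30 (2E,4E,6R)-6-({[tert-butyl(diphenyl)silyl]oxy}methyl)octa-2,4-dien-1-ol
Conditions: iBu2AlH (2.5 equiv), CH2Cl2, −78 °C; aq. potassium sodium tartrate
Reagents that add atoms: none
Why: Aluminium hydride 1,2-reduction of the conjugated ester gives the dienol without conjugate reduction or loss of the silyl ether.

Step 17
Reactants: 30 (2E,4E,6R)-6-({[tert-butyl(diphenyl)silyl]oxy}methyl)octa-2,4-dien-1-ol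
Product: 31 (2E,4E,6R)-6-({[tert-butyl(diphenyl)silyl]oxy}methyl)octa-2,4-dienal
Conditions: MnO2 (activated, excess), CH2Cl2, rt
Reagents that add atoms: none
Why: MnO2 oxidizes allylic alcohols selectively and under neutral conditions, so alkene geometry and the C6 centre should be preserved.

Step 18
Reactants: 31 (2E,4E,6R)-6-({[tert-butyl(diphenyl)silyl]oxy}methyl)octa-2,4-dienal; 32 (triphenylphosphoranylidene)acetaldehyde
Product: 33 (2E,4E,6E,8R)-8-({[tert-butyl(diphenyl)silyl]oxy}methyl)deca-2,4,6-trienal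
Conditions: 32 (1.3 equiv), toluene, 80 °C
Reagents that add atoms: none
Why: Wittig olefination with the stabilized formyl ylide should add two carbons as an E-enal, and the trienal product is less electrophilic than the dienal, which limits a second homologation.

Step 19
Reactants: 18 5-[cis-1,4-bis(triethylsilyloxy)cyclohexyl]-3-iodo-2,4-bis[2-(trimethylsilyl)ethoxy]pyridine 1-oxide; 33 (2E,4E,6E,8R)-8-({[tert-butyl(diphenyl)silyl]oxy}methyl)deca-2,4,6-trienal
Product: 35 (2E,4E,6E,8R)-1-{5-[cis-1,4-bis(triethylsilyloxy)cyclohexyl]-1-oxido-2,4-bis[2-(trimethylsilyl)ethoxy]pyridin-1-ium-3-yl}-8-({[tert-butyl(diphenyl)silyl]oxy}methyl)deca-2,4,6-trien-1-ol (both C1 epimers), via 3-chloromagnesio pyridine N-oxide 34 (not isolated)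
Conditions: iPrMgCl·LiCl (1.1 equiv), THF, −40 °C; then 33 (1.2 equiv), −40 → 0 °C; aq. NH4Cl
Reagents that add atoms: none
Why: Iodine–magnesium exchange on an iodopyridine N-oxide should outrun deprotonation at C6 at low temperature, and the arylmagnesium held between two alkoxy groups adds 1,2 to the trienal (Grignard addition), the uncontrolled carbinol centre being removed in step 20.

Step 20
Reactants: 35 the C1 carbinol from step 19
Product: 36 (2E,4E,6E,8R)-1-{5-[cis-1,4-bis(triethylsilyloxy)cyclohexyl]-1-oxido-2,4-bis[2-(trimethylsilyl)ethoxy]pyridin-1-ium-3-yl}-8-({[tert-butyl(diphenyl)silyl]oxy}methyl)deca-2,4,6-trien-1-one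
Conditions: Dess–Martin periodinane (1.5 equiv), pyridine, CH2Cl2, 0 °C → rt
Reagents that add atoms: none
Why: Dess–Martin oxidation of the doubly activated (allylic and aryl-substituted) secondary alcohol should give the aryl trienyl ketone without touching the N-oxide, the silyl ethers or the triene.

Step 21
Reactants: 36 the fully protected trienone from step 20
Product: 37 1,4-dihydroxy-5-(cis-1,4-dihydroxycyclohexyl)-3-[(2E,4E,6E,8R)-8-(hydroxymethyl)deca-2,4,6-trienoyl]pyridin-2(1H)-one
Conditions: Bu4NF (8 equiv), THF, 0 °C → rt; aq. NH4Cl/citric acid work-up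
Reagents that add atoms: none
Why: Fluoride cleaves the three O–Si ethers and fragments both 2-(trimethylsilyl)ethyl ethers by β-elimination (ethene and Me3SiF), the leaving groups being the acyl-stabilized 4-oxide and the 2-oxidopyridine N-oxide, which tautomerizes to the 1-hydroxy-2-pyridone.

**Compound list**

1 | 5-bromo-2,4-dichloropyridine | Clc1cc(Cl)c(Br)cn1 | starting material
2 | 2-(trimethylsilyl)ethanol | C[Si](C)(C)CCO | starting material
3 | 5-bromo-2-chloro-4-[2-(trimethylsilyl)ethoxy]pyridine | C[Si](C)(C)CCOc1cc(Cl)ncc1Br | intermediate (not isolated)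
4 | 5-bromo-2,4-bis[2-(trimethylsilyl)ethoxy]pyridine | C[Si](C)(C)CCOc1cc(OCC[Si](C)(C)C)c(Br)cn1 | intermediate
5 | 3-ethoxycyclohex-2-en-1-one | CCOC1=CC(=O)CCC1 | starting material
6 | {4,6-bis[2-(trimethylsilyl)ethoxy]pyridin-3-yl}lithium | [Li]c1cnc(OCC[Si](C)(C)C)cc1OCC[Si](C)(C)C | intermediate (not isolated)
7 | lithium 1-{4,6-bis[2-(trimethylsilyl)ethoxy]pyridin-3-yl}-3-ethoxycyclohex-2-en-1-olate (racemic) | CCOC1=CC(O[Li])(c2cnc(OCC[Si](C)(C)C)cc2OCC[Si](C)(C)C)CCC1 | intermediate (not isolated)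
8 | 3-{4,6-bis[2-(trimethylsilyl)ethoxy]pyridin-3-yl}cyclohex-2-en-1-one | O=C1C=C(c2cnc(OCC[Si](C)(C)C)cc2OCC[Si](C)(C)C)CCC1 | intermediate
9 | lithium 5-{4,6-bis[2-(trimethylsilyl)ethoxy]pyridin-3-yl}cyclohexa-1,5-dien-1-olate | [Li]OC1=CCCC(c2cnc(OCC[Si](C)(C)C)cc2OCC[Si](C)(C)C)=C1 | intermediate (not isolated)
10 | 5-{4,6-bis[2-(trimethylsilyl)ethoxy]pyridin-3-yl}cyclohexa-1,5-dien-1-yl trifluoromethanesulfonate | O=S(=O)(OC1=CCCC(c2cnc(OCC[Si](C)(C)C)cc2OCC[Si](C)(C)C)=C1)C(F)(F)F | intermediate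
11 | 5-(cyclohexa-1,3-dien-1-yl)-2,4-bis[2-(trimethylsilyl)ethoxy]pyridine | C[Si](C)(C)CCOc1cc(OCC[Si](C)(C)C)c(C2=CC=CCC2)cn1 | intermediate (key-step precursor)
12 | 1-{4,6-bis[2-(trimethylsilyl)ethoxy]pyridin-3-yl}-2,3-dioxabicyclo[2.2.2]oct-5-ene (racemic; one enantiomer drawn) | C[Si](C)(C)CCOc1cc(OCC[Si](C)(C)C)c([C@]2(O3)C=C[C@@H](O3)CC2)cn1 | intermediate (key-step product)
13 | cis-1-{4,6-bis[2-(trimethylsilyl)ethoxy]pyridin-3-yl}cyclohex-2-ene-1,4-diol (racemic; one enantiomer drawn) | C[Si](C)(C)CCOc1cc(OCC[Si](C)(C)C)c([C@]2(O)C=C[C@@H](O)CC2)cn1 | intermediate (not isolated)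
14 | cis-1-{4,6-bis[2-(trimethylsilyl)ethoxy]pyridin-3-yl}cyclohexane-1,4-diol (achiral) | C[Si](C)(C)CCOc1cc(OCC[Si](C)(C)C)c([C@]2(O)CC[C@@H](O)CC2)cn1 | intermediate
15 | 5-[cis-1,4-bis(triethylsilyloxy)cyclohexyl]-2,4-bis[2-(trimethylsilyl)ethoxy]pyridine | C[Si](C)(C)CCOc1cc(OCC[Si](C)(C)C)c([C@]2(O[Si](CC)(CC)CC)CC[C@@H](O[Si](CC)(CC)CC)CC2)cn1 | intermediate
16 | {5-[cis-1,4-bis(triethylsilyloxy)cyclohexyl]-2,4-bis[2-(trimethylsilyl)ethoxy]pyridin-3-yl}lithium | C[Si](C)(C)CCOc1c([Li])c(OCC[Si](C)(C)C)c([C@]2(O[Si](CC)(CC)CC)CC[C@@H](O[Si](CC)(CC)CC)CC2)cn1 | intermediate (not isolated)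
17 | 5-[cis-1,4-bis(triethylsilyloxy)cyclohexyl]-3-iodo-2,4-bis[2-(trimethylsilyl)ethoxy]pyridine | C[Si](C)(C)CCOc1c(I)c(OCC[Si](C)(C)C)c([C@]2(O[Si](CC)(CC)CC)CC[C@@H](O[Si](CC)(CC)CC)CC2)cn1 | intermediate
18 | 5-[cis-1,4-bis(triethylsilyloxy)cyclohexyl]-3-iodo-2,4-bis[2-(trimethylsilyl)ethoxy]pyridine 1-oxide | C[Si](C)(C)CCOc1c(I)c(OCC[Si](C)(C)C)c([C@]2(O[Si](CC)(CC)CC)CC[C@@H](O[Si](CC)(CC)CC)CC2)c[n+]1[O-] | intermediate
19 | (R)-4-benzyl-1,3-oxazolidin-2-one | O=C1OC[C@@H](Cc2ccccc2)N1 | starting material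
20 | butanoyl chloride | CCCC(Cl)=O | starting material
21 | lithium salt of (R)-4-benzyl-1,3-oxazolidin-2-one (N-lithiated) | [Li]N1[C@H](Cc2ccccc2)COC1=O | intermediate (not isolated)
22 | (4R)-4-benzyl-3-butanoyl-1,3-oxazolidin-2-one | CCCC(=O)N1[C@H](Cc2ccccc2)COC1=O | intermediate
23 | trichlorotitanium Z-enolate of 22 | CC/C=C(\O[Ti](Cl)(Cl)Cl)N1[C@H](Cc2ccccc2)COC1=O | intermediate (not isolated)
24 | (4R)-4-benzyl-3-[(2S)-2-(hydroxymethyl)butanoyl]-1,3-oxazolidin-2-one | CC[C@@H](CO)C(=O)N1[C@H](Cc2ccccc2)COC1=O | intermediate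
25 | (4R)-4-benzyl-3-[(2S)-2-({[tert-butyl(diphenyl)silyl]oxy}methyl)butanoyl]-1,3-oxazolidin-2-one | CC[C@@H](CO[Si](c1ccccc1)(c1ccccc1)C(C)(C)C)C(=O)N1[C@H](Cc2ccccc2)COC1=O | intermediate
26 | (2R)-2-({[tert-butyl(diphenyl)silyl]oxy}methyl)butan-1-ol | CC[C@@H](CO[Si](c1ccccc1)(c1ccccc1)C(C)(C)C)CO | intermediate
27 | (2S)-2-({[tert-butyl(diphenyl)silyl]oxy}methyl)butanal | CC[C@@H](CO[Si](c1ccccc1)(c1ccccc1)C(C)(C)C)C=O | intermediate
28 | ethyl (E)-4-(diethoxyphosphoryl)but-2-enoate (triethyl 4-phosphonocrotonate) | CCOC(=O)/C=C/CP(=O)(OCC)OCC | starting material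
29 | ethyl (2E,4E,6R)-6-({[tert-butyl(diphenyl)silyl]oxy}methyl)octa-2,4-dienoate | CC[C@@H](CO[Si](c1ccccc1)(c1ccccc1)C(C)(C)C)/C=C/C=C/C(=O)OCC | intermediate
30 | (2E,4E,6R)-6-({[tert-butyl(diphenyl)silyl]oxy}methyl)octa-2,4-dien-1-ol | CC[C@@H](CO[Si](c1ccccc1)(c1ccccc1)C(C)(C)C)/C=C/C=C/CO | intermediate
31 | (2E,4E,6R)-6-({[tert-butyl(diphenyl)silyl]oxy}methyl)octa-2,4-dienal | CC[C@@H](CO[Si](c1ccccc1)(c1ccccc1)C(C)(C)C)/C=C/C=C/C=O | intermediate
32 | (triphenylphosphoranylidene)acetaldehyde | O=CC=P(c1ccccc1)(c1ccccc1)c1ccccc1 | starting material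
33 | (2E,4E,6E,8R)-8-({[tert-butyl(diphenyl)silyl]oxy}methyl)deca-2,4,6-trienal | CC[C@@H](CO[Si](c1ccccc1)(c1ccccc1)C(C)(C)C)/C=C/C=C/C=C/C=O | intermediate
34 | chloro{5-[cis-1,4-bis(triethylsilyloxy)cyclohexyl]-1-oxido-2,4-bis[2-(trimethylsilyl)ethoxy]pyridin-1-ium-3-yl}magnesium | C[Si](C)(C)CCOc1c([Mg]Cl)c(OCC[Si](C)(C)C)c([C@]2(O[Si](CC)(CC)CC)CC[C@@H](O[Si](CC)(CC)CC)CC2)c[n+]1[O-] | intermediate (not isolated)
35 | (2E,4E,6E,8R)-1-{5-[cis-1,4-bis(triethylsilyloxy)cyclohexyl]-1-oxido-2,4-bis[2-(trimethylsilyl)ethoxy]pyridin-1-ium-3-yl}-8-({[tert-butyl(diphenyl)silyl]oxy}methyl)deca-2,4,6-trien-1-ol (both C1 epimers) | CC[C@@H](CO[Si](c1ccccc1)(c1ccccc1)C(C)(C)C)/C=C/C=C/C=C/C(O)c1c(OCC[Si](C)(C)C)c([C@]2(O[Si](CC)(CC)CC)CC[C@@H](O[Si](CC)(CC)CC)CC2)c[n+]([O-])c1OCC[Si](C)(C)C | intermediate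
36 | (2E,4E,6E,8R)-1-{5-[cis-1,4-bis(triethylsilyloxy)cyclohexyl]-1-oxido-2,4-bis[2-(trimethylsilyl)ethoxy]pyridin-1-ium-3-yl}-8-({[tert-butyl(diphenyl)silyl]oxy}methyl)deca-2,4,6-trien-1-one | CC[C@@H](CO[Si](c1ccccc1)(c1ccccc1)C(C)(C)C)/C=C/C=C/C=C/C(=O)c1c(OCC[Si](C)(C)C)c([C@]2(O[Si](CC)(CC)CC)CC[C@@H](O[Si](CC)(CC)CC)CC2)c[n+]([O-])c1OCC[Si](C)(C)C | intermediate
37 | 1,4-dihydroxy-5-(cis-1,4-dihydroxycyclohexyl)-3-[(2E,4E,6E,8R)-8-(hydroxymethyl)deca-2,4,6-trienoyl]pyridin-2(1H)-one | CC[C@H](/C=C/C=C/C=C/C(=O)c1c(O)c([C@]2(O)CC[C@@H](O)CC2)cn(O)c1=O)CO | target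

**Totals and risks**

Total step count: 21. Longest linear sequence: 12 steps (steps 1–9, then 19–21; the side-chain arm, steps 10–18 then 19–21, is equally long).

Steps most likely to fail:

1. Step 5. The photooxygenation may be diverted into ene hydroperoxidation at the C5'/C6' methylenes followed by loss of H2O2 and aromatization, or the endoperoxide may rearrange through bridgehead deprotonation before it is reduced. The fallback sets out from 4 and comes back at 14. Aryllithium 6, generated from 4 as in step 2, would be added at −78 °C to commercial 4-[(tert-butyldimethylsilyl)oxy]cyclohexan-1-one (CC(C)(C)[Si](C)(C)OC1CCC(=O)CC1). Equatorial attack of the bulky aryllithium on the chair with an equatorial silyloxy group should favour the axial tertiary alcohol, cis-1-{4,6-bis[2-(trimethylsilyl)ethoxy]pyridin-3-yl}-4-[(tert-butyldimethylsilyl)oxy]cyclohexan-1-ol F1, which is separable from its trans isomer by chromatography. Bu4NF in THF at 0 °C would then remove the alkyl silyl ether, the aryl 2-(trimethylsilyl)ethyl ethers of the unactivated pyridine being expected to persist at that temperature, and deliver diol 14.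

2. Step 19. Deprotonation at C6 or nucleophilic addition to the N-oxide ring may compete with iodine–magnesium exchange, or slow addition of the hindered arylmagnesium may allow it to decompose. The fallback sets out from 15 and comes back at 36. The 3-lithio species 16 (step 8 conditions) would be quenched with N-methoxy-N-methylacetamide (CON(C)C(C)=O) to give 1-{5-[cis-1,4-bis(triethylsilyloxy)cyclohexyl]-2,4-bis[2-(trimethylsilyl)ethoxy]pyridin-3-yl}ethan-1-one F2. mCPBA would convert it into the corresponding pyridine 1-oxide F3. Enolization with LiN(SiMe3)2 at −78 °C and aldol addition to dienal 31 would give the β-hydroxy ketone (4E,6E,8R)-1-{5-[cis-1,4-bis(triethylsilyloxy)cyclohexyl]-1-oxido-2,4-bis[2-(trimethylsilyl)ethoxy]pyridin-1-ium-3-yl}-8-({[tert-butyl(diphenyl)silyl]oxy}methyl)-3-hydroxydeca-4,6-dien-1-one F4. Mesylation and elimination (MsCl, Et3N, CH2Cl2, 0 °C → rt) would then form the C2=C3 E-alkene of 36, so the N-oxide never meets an organomagnesium reagent.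

3. Step 6. Hydrogenolysis of the tertiary C1'–O bond (aryl-activated and, in intermediate 13, allylic) or metal-induced isomerization of the allylic alcohol may erode the diol. The fallback sets out from 12 and comes back at 14. Diimide, generated from dipotassium azodicarboxylate and AcOH in MeOH/CH2Cl2 at 0 °C, would saturate the bicyclic alkene without touching the O–O bond and give 1-{4,6-bis[2-(trimethylsilyl)ethoxy]pyridin-3-yl}-2,3-dioxabicyclo[2.2.2]octane F5. Zinc dust in AcOH/CH2Cl2 at 0 °C would then cleave the peroxide to diol 14 with no metal hydride surface and no allylic alcohol involved.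

**Further compounds**

F1 | step 5 | cis-1-{4,6-bis[2-(trimethylsilyl)ethoxy]pyridin-3-yl}-4-[(tert-butyldimethylsilyl)oxy]cyclohexan-1-ol | C[Si](C)(C)CCOc1cc(OCC[Si](C)(C)C)c([C@]2(O)CC[C@@H](O[Si](C)(C)C(C)(C)C)CC2)cn1
F2 | step 19 | 1-{5-[cis-1,4-bis(triethylsilyloxy)cyclohexyl]-2,4-bis[2-(trimethylsilyl)ethoxy]pyridin-3-yl}ethan-1-one | CC(=O)c1c(OCC[Si](C)(C)C)c([C@]2(O[Si](CC)(CC)CC)CC[C@@H](O[Si](CC)(CC)CC)CC2)cnc1OCC[Si](C)(C)C
F3 | step 19 | 3-acetyl-5-[cis-1,4-bis(triethylsilyloxy)cyclohexyl]-2,4-bis[2-(trimethylsilyl)ethoxy]pyridine 1-oxide | CC(=O)c1c(OCC[Si](C)(C)C)c([C@]2(O[Si](CC)(CC)CC)CC[C@@H](O[Si](CC)(CC)CC)CC2)c[n+]([O-])c1OCC[Si](C)(C)C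
F4 | step 19 | (4E,6E,8R)-1-{5-[cis-1,4-bis(triethylsilyloxy)cyclohexyl]-1-oxido-2,4-bis[2-(trimethylsilyl)ethoxy]pyridin-1-ium-3-yl}-8-({[tert-butyl(diphenyl)silyl]oxy}methyl)-3-hydroxydeca-4,6-dien-1-one (both C3 epimers) | CC[C@@H](CO[Si](c1ccccc1)(c1ccccc1)C(C)(C)C)/C=C/C=C/C(O)CC(=O)c1c(OCC[Si](C)(C)C)c([C@]2(O[Si](CC)(CC)CC)CC[C@@H](O[Si](CC)(CC)CC)CC2)c[n+]([O-])c1OCC[Si](C)(C)C
F5 | step 6 | 1-{4,6-bis[2-(trimethylsilyl)ethoxy]pyridin-3-yl}-2,3-dioxabicyclo[2.2.2]octane | C[Si](C)(C)CCOc1cc(OCC[Si](C)(C)C)c(C23CCC(CC2)OO3)cn1
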